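**Retrosynthetic overview**

1. The strategy rests on the (E)-3-alkylidene succinimide: the five-membered imide C13–C14–C15(=O)–N–C16(=O) with the exocyclic C12=C13 bond. It is cut at C13–C16 and C16–N into CO, a hydrogen on C12 and the 3-alkynamide 15 (C12≡C13, C15 primary amide).
2. 15 ⇒ terminal alkyne 11 + ethyl diazoacetate 12 (C13–C14, copper); nitrogen comes in by aluminium-amide aminolysis and the C7 acetate goes on last. 11 ⇒ C12 aldehyde 9 + Ohira–Bestmann reagent 10 (C13).
3. The 7β-hydroxyl ⇐ allylic oxidation of the 8(17)-alkene 5 (gives 7α), oxidation and axial hydride delivery. 5 ⇐ Weinreb opening and dehydration of lactone 2.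
4. 2 ⇐ C2–H chlorination of (+)-sclareolide 1, which supplies the trans-decalin (rings A and B) with C5, C9 and C10 already set.
5. Ring order: rings A and B are bought, the lactone ring is opened, and the imide ring is the only ring formed, in the last step.

Key step: step 12

Assumption: atoms carry labdane numbers (C16 is the carbon delivered by CO), and the N-chloroamide of step 1 is used as a purchased reagent.

**Route**

Step 1
Reactants: 1 (+)-sclareolide
Product: 2 2α-chlorosclareolide
Conditions: N-chloro-N-tert-butyl-3,5-bis(trifluoromethyl)benzamide (1.1 equiv), Cs2CO3 (acid scavenger), PhH, visible light, 55 °C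
Reagents that add atoms: N-chloro-N-tert-butyl-3,5-bis(trifluoromethyl)benzamide, CC(C)(C)N(Cl)C(=O)c1cc(cc(c1)C(F)(F)F)C(F)(F)F
Why: Radical C–H chlorination by an N-chloroamide (amidyl radical hydrogen abstraction, then chlorine atom transfer in a chain) is expected to take the most accessible and most electron-rich methylene hydrogen, at C2 of ring A far from the electron-poor lactone, and the C2 radical should accept chlorine on its α face because the β (axial) side is shielded by the axial methyl groups on C4 and C10, which sets the equatorial 2α-chloride.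

Step 2
Reactants: 2 2α-chlorosclareolide
Product: 3 N-methoxy-N-methyl-2α-chloro-8α-hydroxy-13,14,15,16-tetranorlabdan-12-amide
Conditions: MeNH(OMe)·HCl, Me3Al, CH2Cl2, 0 °C → rt; cold dilute aq. HCl work-up
Reagents that add atoms: N,O-dimethylhydroxylamine hydrochloride, CNOC.Cl
Why: Weinreb aminolysis with an aluminium amide attacks the lactone carbonyl C12 only, so the γ-lactone opens with the C8–O bond and the 8α configuration untouched, and the hindered equatorial secondary chloride does not react with the organoaluminium reagent at room temperature.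

Step 3
Reactants: 3 N-methoxy-N-methyl-2α-chloro-8α-hydroxy-13,14,15,16-tetranorlabdan-12-amide
Product: 5 N-methoxy-N-methyl-2α-chloro-13,14,15,16-tetranorlabd-8(17)-en-12-amide, via C8 chlorosulfite 4 (not isolated)
Conditions: SOCl2, pyridine, CH2Cl2, −78 °C
Reagents that add atoms: none
Why: Dehydration through the chlorosulfite is an E2 elimination in which the equatorial 8α leaving group has no antiperiplanar ring hydrogen, so pyridine should remove a hydrogen of the C17 methyl group and give mainly the exocyclic 8(17)-alkene at low temperature, the endocyclic isomers being removed by chromatography.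

Step 4
Reactants: 5 N-methoxy-N-methyl-2α-chloro-13,14,15,16-tetranorlabd-8(17)-en-12-amide
Product: 6 N-methoxy-N-methyl-2α-chloro-7α-hydroxy-13,14,15,16-tetranorlabd-8(17)-en-12-amide
Conditions: SeO2 (0.5 equiv), t-BuOOH (3 equiv), CH2Cl2, rt
Reagents that add atoms: tert-butyl hydroperoxide, CC(C)(C)OO (oxygen relayed by the catalytic selenium dioxide, O=[Se]=O)
Why: Selenium dioxide allylic oxidation (ene reaction, then [2,3]-sigmatropic shift of the allylseleninic acid) prefers the ring CH2 at C7 to the tertiary C9–H, and delivers oxygen along the axial direction on the α face, so the 7α-alcohol is expected and its configuration is corrected in steps 5 and 6.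

Step 5
Reactants: 6 N-methoxy-N-methyl-2α-chloro-7α-hydroxy-13,14,15,16-tetranorlabd-8(17)-en-12-amide
Product: 7 N-methoxy-N-methyl-2α-chloro-7-oxo-13,14,15,16-tetranorlabd-8(17)-en-12-amide
Conditions: Dess–Martin periodinane, pyridine, CH2Cl2, 0 °C; crude product used at once
Reagents that add atoms: none
Why: Dess–Martin oxidation converts the secondary allylic alcohol into the α-methylene ketone under pyridine-buffered conditions, and the crude enone is reduced at once because acid or base could move the C8=C17 bond into the ring and so erase the C9 centre.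

Step 6
Reactants: 7 N-methoxy-N-methyl-2α-chloro-7-oxo-13,14,15,16-tetranorlabd-8(17)-en-12-amide
Product: 8 N-methoxy-N-methyl-2α-chloro-7β-hydroxy-13,14,15,16-tetranorlabd-8(17)-en-12-amide
Conditions: NaBH4, CeCl3·7H2O, MeOH, −78 °C
Reagents that add atoms: none
Why: Luche reduction gives 1,2-addition to the enone, and the small borohydride should approach C7 along the axial trajectory on the α face, where it meets only the axial hydrogens on C5 and C9, so the new C7 stereocentre should carry the equatorial 7β-hydroxyl, while the Weinreb amide is inert to borohydride at low temperature.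

Step 7
Reactants: 8 N-methoxy-N-methyl-2α-chloro-7β-hydroxy-13,14,15,16-tetranorlabd-8(17)-en-12-amide
Product: 9 2α-chloro-7β-hydroxy-13,14,15,16-tetranorlabd-8(17)-en-12-al
Conditions: DIBAL-H (2.5 equiv), THF, −78 °C; aq. Rochelle salt
Reagents that add atoms: none
Why: DIBAL-H reduction of a Weinreb amide stops at the chelated aluminium hemiaminal, which releases the C12 aldehyde only on work-up, the first equivalent of hydride being spent on the free hydroxyl.

Step 8
Reactants: 9 2α-chloro-7β-hydroxy-13,14,15,16-tetranorlabd-8(17)-en-12-al; 10 dimethyl (1-diazo-2-oxopropyl)phosphonate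
Product: 11 2α-chloro-7β-hydroxy-14,15,16-trinorlabd-8(17)-en-12-yne
Conditions: K2CO3, MeOH, 0 °C → rt
Reagents that add atoms: none
Why: Seyferth–Gilbert homologation in the Ohira–Bestmann form (methanolysis of 10 to the diazomethylphosphonate anion, Horner–Wadsworth–Emmons-type addition to the aldehyde, loss of phosphate and nitrogen, 1,2-hydrogen shift) turns the C12 aldehyde into the terminal C12≡C13 alkyne under potassium carbonate in methanol, conditions that cannot epimerise C9 because it is β to the carbonyl group.

Step 9
Reactants: 11 2α-chloro-7β-hydroxy-14,15,16-trinorlabd-8(17)-en-12-yne; 12 ethyl diazoacetate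
Product: 13 ethyl 2α-chloro-7β-hydroxy-16-norlabd-8(17)-en-12-yn-15-oate
Conditions: CuI (10 mol%), MeCN, rt, slow addition of 12
Reagents that add atoms: none
Why: Copper(I)-catalysed coupling of a terminal alkyne with a diazoacetate (copper acetylide, copper carbene, migratory insertion, protonation) forms the C13–C14 bond and gives the 3-alkynoate in the absence of base, so that no allenoate should form, and the acetylide pathway is expected to outrun cyclopropanation of the hindered C8=C17 alkene and O–H insertion at C7.

Step 10
Reactants: 13 ethyl 2α-chloro-7β-hydroxy-16-norlabd-8(17)-en-12-yn-15-oate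
Product: 14 2α-chloro-7β-hydroxy-16-norlabd-8(17)-en-12-yn-15-amide
Conditions: Me3Al, NH4Cl, toluene, 0 °C → rt, then 13, 40–50 °C; cold dilute aq. HCl work-up
Reagents that add atoms: ammonium chloride, [NH4+].[Cl-]
Why: Aminolysis of an ester by methylchloroaluminium amide (Weinreb's aluminium amide method) delivers NH2 to the aluminium-bound ester in an aprotic medium free of amine base, which is chosen over ammonia in methanol because a 3-alkynoate isomerises to the 2,3-allenoate under basic conditions, and the C7 hydroxyl is simply carried as its aluminium alkoxide.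

Step 11
Reactants: 14 2α-chloro-7β-hydroxy-16-norlabd-8(17)-en-12-yn-15-amide
Product: 15 7β-acetoxy-2α-chloro-16-norlabd-8(17)-en-12-yn-15-amide
Conditions: Ac2O, pyridine, CH2Cl2, 0 °C → rt
Reagents that add atoms: acetic anhydride, CC(=O)OC(C)=O
Why: Acetylation of the equatorial secondary alcohol with acetic anhydride in pyridine is far faster than N-acylation of the primary amide, and pyridine is too weak a base to isomerise the 3-alkynamide to the allenamide.

Step 12
Reactants: 15 7β-acetoxy-2α-chloro-16-norlabd-8(17)-en-12-yn-15-amide
Product: 16 (12E)-7β-acetoxy-2α-chlorolabda-8(17),12-diene-15,16-dicarboximide (CNP0220384.1)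
Conditions: Pd2(dba)3 (2.5 mol%), Xantphos (6 mol%), (PhO)2P(O)OH (10 mol%), CO (10 bar), THF, 50 °C
Reagents that add atoms: carbon monoxide, [C-]#[O+]
Why: Proposed new method: a palladium hydride formed from Pd(0) and the acid adds syn across C12≡C13; with palladium on C13 the C15 amide oxygen holds a five-membered chelate, CO inserts to give the C16 acyl palladium, and the amide nitrogen is acylated (directly or through the isoimide, which should rearrange under acid), releasing Pd(0) for the next cycle. The closest known reactions are the palladium-hydride cyclocarbonylations of alkynols and alkynylamines to α-alkylidene lactones and lactams and the hydroamidocarbonylations in which an amide N–H captures an acyl palladium to give an imide; closing an internal 3-alkynamide to a succinimide in this way has not been shown. The imide ring C13–C14–C15–N–C16 closes by 5-exo-trig attack of nitrogen on the acyl carbon. No stereocentre is formed; the alkene geometry follows from the syn addition, which puts the hydrogen on C12 and C16 on C13 on the same side, so that C11 is trans to C16 (E). The step needs palladium on C13 and reaction at the alkyne only: hydropalladation is reversible and an acyl palladium on C12 would hold the amide chain trans to itself and cannot cyclise, so ring closure drains the C13 isomer, while the hindered 1,1-disubstituted C8=C17 alkene, the equatorial allylic acetate (its C7–O bond lies near the nodal plane of the π bond and ionises slowly) and the secondary chloride are much less reactive than the alkyne. A weak acid, moderate temperature and a short reaction time are chosen so that the C12=C13 bond does not move into the ring to give the maleimide.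

**Compound list**

1 | (+)-sclareolide | C[C@@]12CC[C@H]3C(C)(C)CCC[C@]3(C)[C@H]1CC(=O)O2 | starting material
2 | 2α-chlorosclareolide (equatorial chloride on C2) | C[C@@]12CC[C@H]3C(C)(C)C[C@H](Cl)C[C@]3(C)[C@H]1CC(=O)O2 | intermediate
3 | N-methoxy-N-methyl-2α-chloro-8α-hydroxy-13,14,15,16-tetranorlabdan-12-amide (opened lactone, tertiary 8α-OH) | C[C@@]1(O)CC[C@H]2C(C)(C)C[C@H](Cl)C[C@]2(C)[C@H]1CC(=O)N(C)OC | intermediate
4 | C8 chlorosulfite of 3 (not isolated) | C[C@@]1(OS(Cl)=O)CC[C@H]2C(C)(C)C[C@H](Cl)C[C@]2(C)[C@H]1CC(=O)N(C)OC | intermediate
5 | N-methoxy-N-methyl-2α-chloro-13,14,15,16-tetranorlabd-8(17)-en-12-amide (exocyclic C8=C17) | C=C1CC[C@H]2C(C)(C)C[C@H](Cl)C[C@]2(C)[C@H]1CC(=O)N(C)OC | intermediate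
6 | N-methoxy-N-methyl-2α-chloro-7α-hydroxy-13,14,15,16-tetranorlabd-8(17)-en-12-amide (axial 7α-OH) | C=C1[C@H](O)C[C@H]2C(C)(C)C[C@H](Cl)C[C@]2(C)[C@H]1CC(=O)N(C)OC | intermediate
7 | N-methoxy-N-methyl-2α-chloro-7-oxo-13,14,15,16-tetranorlabd-8(17)-en-12-amide (α-methylene ketone) | C=C1C(=O)C[C@H]2C(C)(C)C[C@H](Cl)C[C@]2(C)[C@H]1CC(=O)N(C)OC | intermediate
8 | N-methoxy-N-methyl-2α-chloro-7β-hydroxy-13,14,15,16-tetranorlabd-8(17)-en-12-amide (equatorial 7β-OH) | C=C1[C@@H](O)C[C@H]2C(C)(C)C[C@H](Cl)C[C@]2(C)[C@H]1CC(=O)N(C)OC | intermediate
9 | 2α-chloro-7β-hydroxy-13,14,15,16-tetranorlabd-8(17)-en-12-al | C=C1[C@@H](O)C[C@H]2C(C)(C)C[C@H](Cl)C[C@]2(C)[C@H]1CC=O | intermediate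
10 | dimethyl (1-diazo-2-oxopropyl)phosphonate | CC(=O)C(=[N+]=[N-])P(=O)(OC)OC | starting material
11 | 2α-chloro-7β-hydroxy-14,15,16-trinorlabd-8(17)-en-12-yne (terminal C12≡C13 alkyne) | C=C1[C@@H](O)C[C@H]2C(C)(C)C[C@H](Cl)C[C@]2(C)[C@H]1CC#C | intermediate
12 | ethyl diazoacetate | CCOC(=O)C=[N+]=[N-] | starting material
13 | ethyl 2α-chloro-7β-hydroxy-16-norlabd-8(17)-en-12-yn-15-oate (3-alkynoate) | C=C1[C@@H](O)C[C@H]2C(C)(C)C[C@H](Cl)C[C@]2(C)[C@H]1CC#CCC(=O)OCC | intermediate
14 | 2α-chloro-7β-hydroxy-16-norlabd-8(17)-en-12-yn-15-amide | C=C1[C@@H](O)C[C@H]2C(C)(C)C[C@H](Cl)C[C@]2(C)[C@H]1CC#CCC(N)=O | intermediate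
15 | 7β-acetoxy-2α-chloro-16-norlabd-8(17)-en-12-yn-15-amide (key-step precursor) | C=C1[C@@H](OC(C)=O)C[C@H]2C(C)(C)C[C@H](Cl)C[C@]2(C)[C@H]1CC#CCC(N)=O | intermediate
16 | (12E)-7β-acetoxy-2α-chlorolabda-8(17),12-diene-15,16-dicarboximide (CNP0220384.1) | C=C1[C@@H](OC(C)=O)C[C@H]2C(C)(C)C[C@H](Cl)C[C@]2(C)[C@H]1C/C=C1\CC(=O)NC1=O | target

**Step count**

Total: 12 steps. Longest linear sequence: 12 steps (1 to 16).

**Steps most likely to fail**

First, step 12, the proposed cyclocarbonylation. Several processes could defeat it:
- hydropalladation of the internal alkyne may be slow or place palladium on C12, so that the acyl palladium is consumed by intermolecular acylation;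
- palladium(0) may ionise the allylic C7 acetate;
- palladium hydride may move the C8=C17 or the new C12=C13 double bond;
- the amide may add to the palladium-bound alkyne without uptake of CO.

The fallback is a Wittig olefination with a stabilised ylide, which is known chemistry for E-alkylidene succinimides. It sets out from hydroxy aldehyde 9. Acetylation (Ac2O, pyridine) should give 7β-acetoxy-2α-chloro-13,14,15,16-tetranorlabd-8(17)-en-12-al F1. F1 is then heated gently in THF or MeOH with 3-(triphenylphosphoranylidene)pyrrolidine-2,5-dione F2, prepared from maleimide and triphenylphosphine. The stabilised ylide should form the C12=C13 bond with E geometry, and the fallback comes back to the route at the target 16.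

Second, step 10, the aminolysis. Propargyl–allenyl isomerisation of the 3-alkynoate at the activated α-position, or incomplete conversion of the ester, may spoil it. The fallback separates hydrolysis from amide formation and sets out from ester 13. Enzymatic hydrolysis (lipase or pig liver esterase, pH 7 phosphate buffer with a cosolvent, rt) should give 2α-chloro-7β-hydroxy-16-norlabd-8(17)-en-12-yn-15-oic acid F3 without exposure to base. F3 is then coupled with the ammonium salt of 1-hydroxybenzotriazole and EDC at 0 °C, a carbodiimide amidation that needs no tertiary amine. It comes back to the route at hydroxy amide 14.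

Third, step 6, the reduction. The hydride may attack the β face or add in the 1,4 sense, and the α-methylene ketone may isomerise before it is reduced. The fallback avoids the ketone and inverts C7 by substitution, setting out from the 7α-alcohol 6. Mitsunobu reaction (4-nitrobenzoic acid, PPh3, DIAD, THF, 0 °C → rt) should give N-methoxy-N-methyl-2α-chloro-7β-(4-nitrobenzoyloxy)-13,14,15,16-tetranorlabd-8(17)-en-12-amide F4 with inversion. Methanolysis (K2CO3, MeOH) then frees the 7β-alcohol, and the fallback comes back to the route at 8.

Further compounds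
F1 | step 12 | 7β-acetoxy-2α-chloro-13,14,15,16-tetranorlabd-8(17)-en-12-al | C=C1[C@@H](OC(C)=O)C[C@H]2C(C)(C)C[C@H](Cl)C[C@]2(C)[C@H]1CC=O
F2 | step 12 | 3-(triphenylphosphoranylidene)pyrrolidine-2,5-dione | O=C1CC(=P(c2ccccc2)(c2ccccc2)c2ccccc2)C(=O)N1
F3 | step 10 | 2α-chloro-7β-hydroxy-16-norlabd-8(17)-en-12-yn-15-oic acid | C=C1[C@@H](O)C[C@H]2C(C)(C)C[C@H](Cl)C[C@]2(C)[C@H]1CC#CCC(=O)O
F4 | step 6 | N-methoxy-N-methyl-2α-chloro-7β-(4-nitrobenzoyloxy)-13,14,15,16-tetranorlabd-8(17)-en-12-amide | C=C1[C@@H](OC(=O)c3ccc(cc3)[N+](=O)[O-])C[C@H]2C(C)(C)C[C@H](Cl)C[C@]2(C)[C@H]1CC(=O)N(C)OC
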